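It is impossible to watch the partner in these runs: intermediate and product were measured, partner was not. So two people at the board read the same curves differently for the new flask, which has the partner charge of amber and teal and the protic impurity of violet.

the same everywhere: substrate 0.010 M

| run | partner | protic impurity | remark | time |
|---|---|---|---|---|
| amber | 9.5 mM | 1 mM | run made earlier |  |
| teal | 9.5 mM | 1.5 mM | run made earlier |  |
| violet | 14 mM | 2 mM | run made earlier |  |
| flask | 9.50 mM | 2.00 mM |  | 8.0 h |

| run | time / h | intermediate / % | product / % |
|---|---|---|---|
| amber | 0.0833 | 10.5 | 3.0 |
| amber | 0.167 | 14.8 | 4.5 |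
| amber | 0.333 | 17.8 | 14.4 |
| amber | 0.667 | 14.5 | 32.2 |
| amber | 1.33 | 7.8 | 55.3 |
| amber | 3.00 | 1.5 | 71.8 |
| amber | 6.00 | 0 | 79.6 |
| teal | 0.0833 | 8.3 | 2.5 |
| teal | 0.167 | 13.1 | 5.9 |
| teal | 0.333 | 17.9 | 14.1 |
| teal | 0.667 | 12.0 | 30.5 |
| teal | 1.33 | 6.2 | 52.5 |
| teal | 3.00 | 3.4 | 70.1 |
| teal | 6.00 | 1.8 | 77.7 |
| violet | 0.0833 | 14.1 | 2.6 |
| violet | 0.250 | 19.8 | 14.4 |
| violet | 0.667 | 17.7 | 40.9 |
| violet | 2.00 | 5.3 | 78.2 |
| violet | 6.00 | 1.6 | 96.5 |

(each reading ± 1 percentage point)

- the analysis behind the earlier runs scatters by 1 percentage point, standard deviation

- time up to 8.0 h at which intermediate stands highest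
- the amount of intermediate, in percent of the substrate charged, at that time
- the first time at which intermediate reaches 4.8%, in the same percent, in min

The first points to teal, whose last reading has 77.7% product where partner minus impurity comes to 80.0% of the substrate charge. He concludes that the impurity takes its share of partner at once, and that the new flask works from the start with 75.0% of the substrate charge in partner. The forecast stands on his side, reading “the impurity as destroying partner”, and gives 2.6 min to the level, a peak of 16.2%, and 0.37 h for the peak.

The second, whose reckoning I hold, answers that a final yield says how much partner is lost, not when. If the loss takes time, the new flask begins with its full 95.0%, as amber and teal did. Its start can then be read from theirs through the early take-up: intermediate plus product at the first reading, divided by that time, averaged over the two runs, which gives 1.46 /h of the substrate charge. The two sums lie 2.7 percentage points apart, with 1 point of scatter on each reading, so I use their mean. Counting all of that take-up as intermediate, my reckoning puts the level at 1.97 min, earlier than the forecast says. Both accept the first's count for the end of the new flask's run, with partner, charged below the substrate, as the limiting reagent.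

The simulation gives 2.08 min to the level, a peak of 16.0%, and 0.314 h for the peak.

    substrate + partner ⇌ intermediate (K = 1400 /M, k = 2.80 /M/min)
    intermediate ⇌ product + released group (K = 0.0220 M, k = 0.0620 /min)
    released group → by-product carried off (k = 0.0630 /min)
    partner + protic impurity → quenched reagent (k = 11.0 /M/min)
    crystals ⇌ released group, rate k5*(cs5 - [released group]) while solid is left; crystals form when [released group] > cs5 (solubility = 3.20 mM, k = 0.670 /min)

At 0.314 h the new flask still holds 24.6% of its own impurity charge, and by 8.00 h it holds 0.375%, with product at 74.2%. The new flask's peak divided by the take-up gives 0.110 h, the peak expressed in hours of take-up. For the neighbour charged with 0.016 M of partner, its other charges as in the new flask, the take-up scaled by partner is 2.46 /h, and the same 0.110 h multiplied by it gives 27.1%. The neighbour's peak stands at 24.7%.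

(All runs are calculated with made-up constants; scatter was added.)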